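## Structural features

The target is a germacrane-type ten-membered carbocycle (C1–C10) bridged by an oxygen between C3 and C10, which creates a 3(2H)-furanone (C10–C1(=O)–C2=C3–O), and fused across C6–C7 to an α-methylene-γ-butyrolactone (O–C6 and C7–C11(=C13)–C12=O). The furanone enol ether continues through a Z-configured, trisubstituted C4=C5 olefin (C15 methyl on C4) to the allylic lactone carbinol C6, so C1 to C6 form one cross-conjugated dienone. Five stereocentres stand side by side, C6 (R), C7 (S), C8 (S), C9 (R) and C10 (R): H6 and H7 are anti (trans lactone), the C8 oxygen is cis to the C7–C11 bond and trans to the C9 oxygen, and the C9 oxygen is cis to the oxygen on the fully substituted C10. O8 carries an isovalerate and O9 an acetate, so two neighbouring secondary hydroxyls have to be distinguished. The fragile groups are the exo-methylene lactone (Michael acceptor), the dienone with its vinylogously acidic C15 and C6 hydrogens, the two esters (acyl migration, translactonisation from O6 to O8) and, in intermediates, any C6 ketone, which makes C7 epimerisable and the C8 oxygen a β-leaving group. The real difficulty is to set the four contiguous centres C7–C10, one of them quaternary, on a medium ring and to close that ring at all. The plan exploits that the ketone carbon C1 and the carbinol carbon C6 lie 1,6 across the ten-membered ring: a temporary C1=C6 bond turns the macrocycle into an octalin whose ring B (C1, C10, C9, C8, C7, C6) holds all four difficult centres and whose ring A (C1–C6, oxygen on C3, methyl on C4) is the Birch-reduction product of a 2-methylanisole, with the C10 hydroxyl five atoms from the C3 carbonyl.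

## Logic of the disconnections

35 ⇒ 34 ⇒ 33 ⇒ 32 ⇒ 31. The acyl–oxygen bonds of the C9 acetate and then of the C8 isovalerate are cut, and each oxygen is traced to a silyl ether of different lability. Esters would not survive dissolving metal or amide bases, and two neighbouring secondary hydroxyls cannot be told apart safely by reactivity alone. The ester problem shrinks to the order of two deprotections. The forward demand is that each hydroxyl is acylated as soon as it is freed, O8 first, because a free O8 can attack the C12 carbonyl and a free O9 can accept the C8 acyl group.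

31 ⇒ 28. The C11=C13 bond is cut. The exo-methylene group is the most electrophilic site and should appear last among the carbon–carbon bonds. The gain is a plain γ-lactone without a Michael acceptor. The demand is kinetic enolisation of the lactone beside a base-sensitive dienone.

28 ⇒ 27 ⇒ 26. The lactone C6–O bond and then the C6–H bond are cut, so C6 becomes a ketone and C12 a free acid. The ketone is what allows the C4=C5 olefin to be made, and it is the carbonyl that the ring cleavage delivers. The demand is a known facial sense of hydride attack on C6 and a ring closure whose stereochemical course (inversion) matches it.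

26 ⇒ 24. The C4=C5 π bond is removed. C4 then needs no control, since either epimer leads to the same olefin. The demand is enolisation of the C6 ketone toward C5, not C7, and the Z geometry.

24 ⇒ 21. The O–C3 bond of the furanone is cut and C1 and C6 are joined by a double bond. This converts a bridged ten-membered triketone problem into a bicyclic octalin in which no medium ring has to be closed. The forward step needs a substrate with one olefin only and a C10 hydroxyl that chooses C3 among three carbonyls.

21 ⇒ 19. Ring A is re-aromatised (retro-Birch). A flat, robust arene then carries ring B through all stereochemical work. The demand is protonation at C2 and C5 only and survival of the benzylic C10–O bond under dissolving metal.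

19 ⇒ 16 ⇒ 15. The O8 and O9 silyl ethers and the free acid are traced to a lactone that ties O8 to C12 and leaves O9 free. O8 and O9 are thus differentiated by construction. The demand is silylation of the secondary O9 beside the tertiary O10 and lactone opening without silyl migration.

15 ⇒ 13 ⇒ 12. The C8–O bond is cut (carboxylate opening of a C8–C9 epoxide) and the epoxide is traced to an olefin beside the C10 carbinol. The C7 arm can reach C8 only from its own face, so C7/C8 cis and C8/C9 trans follow from one epoxide. The demand is that the epoxide forms syn to the C10 hydroxyl.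

12 ⇒ 10 ⇒ 9. The C10–O bond is cut by way of a C9–C10 epoxide and its selenide-mediated transposition to the allylic alcohol. This avoids any C8 ketone beside a C9=C10 styrene olefin, which would be the keto tautomer of a 2-naphthol and would aromatise with loss of C7. The demand is epoxidation anti to the C7 arm.

9 ⇒ 6 + 7. The C10–C14 bond is cut (methyl addition to the aryl ketone, then dehydration). The demand is addition to the ketone in the presence of the ester.

6 ⇒ 4 ⇒ 3. The C1–C10 bond is cut (Friedel–Crafts acylation). The demand is six-membered closure by the longer arm at the position para to the methyl group.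

3 ⇒ 1 + 2. The aryl–C7 bond is cut. An asymmetric conjugate addition sets C7, the only centre made by reagent control, in the first step from two commercial compounds.

## Other disconnections considered

Alternative 1: The cut is C1–C10, with C3–C8 joined in exchange, so the ten-membered ring is traced back to a six-membered ring from the terpene chiral pool. In the forward direction an anionic oxy-Cope [3,3] shift forms C1–C10, breaks C3–C8 and expands the ring by four atoms to give A1.
- In its favour: one pericyclic step makes the medium ring and the quaternary C10 together, and the six-membered ring supplies C6, C7 and the cis C4=C5 olefin.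
- Better than the chosen plan: C13 is present from the start, so no late lactone methylenation is needed, and A1 should be reached in fewer steps than 24.
- Equal: the 1-ethoxy enone of A1 is a masked C1/C3 diketone, so the furanone would be closed by the same cyclodehydration.
- Against it here: C8 and C9 arrive as a trans olefin on a flexible ten-membered ring. Both oxygens would have to be added by face-selective syn-dihydroxylation without a rigid template and then still be distinguished. C12 arrives at the alcohol oxidation level and must be oxidised to the lactone carbonyl beside a dienone. The C10 configuration depends on an enol ether geometry and on one transition-state shape being enforced.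
- Comparison: the concerted shift is mechanistically cleaner than a triketone that must be steered into one cyclisation mode. The chosen plan is stronger on structure, because C7–C10 are set on a six-membered ring fused to an arene and O8/O9 are told apart by a lactone.

Alternative 2: The cut is the C8=C9 double bond, the two carbons being carried as vinyl groups on C7 and C10 of A2. The forward key step is ring-closing metathesis with the second-generation Grubbs catalyst, which would give A3. The C8 and C9 oxygens would then come from epoxidation of A3 and regioselective opening at C8.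
- In its favour: the furanone, the Z olefin and the methylene lactone are assembled on open-chain fragments, and the ring is closed by a catalytic, functional-group-tolerant reaction.
- Better than the chosen plan: convergence and a shorter longest linear sequence.
- Equal: opening at C8 by an isovalerate nucleophile would differentiate O8 and O9 in the bond-forming step, as the lactone does in the chosen plan.
- Against it here: ten-membered rings are among the hardest to close by metathesis. One vinyl group sits on the fully substituted C10, the ring already holds three sp2 arrays, and the exo-methylene lactone is a third olefin that can engage the carbene. After closure the epoxidant must choose one face of a macrocyclic olefin with no directing group, and the opening must occur with inversion at C8.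
- Comparison: the metathesis is reversible and pays the full entropic and strain cost of the medium ring. In the chosen plan the ring is unveiled by cleaving a bond, and C8/C9 are set on a rigid six-membered ring before the macrocycle exists.

Alternative 3: The cut is C7–C11. In the forward direction the diazophosphonoacetate A4, an ester of the C6 hydroxyl of a finished ten-membered furanone core, would give a rhodium carbenoid with Rh2(OAc)4 that inserts into one C7–H bond, closing the γ-lactone and setting C7 in A5. A Horner–Wadsworth–Emmons reaction of A5 with formaldehyde would then give the exo-methylene group.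
- In its favour: lactone and methylene group are made in two mild steps at the very end, and the C11 configuration is irrelevant.
- Better than the chosen plan: the olefination avoids strong-base enolate chemistry on the dienone lactone (step 16), and the lactone itself takes fewer steps.
- Against it here: it is an endgame only and leaves open how the ten-membered core with the trans C8/C9 diol is made. C7–H is an unactivated methylene C–H, deactivated by the neighbouring C8 oxygen. Cyclopropanation of the allylic C4=C5 olefin, insertion α to oxygen at C8 and ylide formation with the acetal oxygens compete. The choice between the two diastereotopic hydrogens on a mobile ring decides whether the lactone is trans.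
- Comparison: in the chosen plan C7 is set first, by asymmetric catalysis on a simple enoate, and the ring-forming problem is solved by the same step that makes the C6 carbonyl.

Key step: step 12

Remarks on the chemistry:
- Atom numbers are those of the germacrane skeleton: ring carbons C1–C10, side chain C11–C13 on C7, C14 on C10, C15 on C4.
- 21 and 24 were checked atom by atom against 35 and carry the target configuration at C7–C10. The two silyl groups are made different (triethylsilyl on O8, tert-butyldimethylsilyl on O9), and C4 is left unassigned because it becomes trigonal in step 13.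
- Hydride attack on the C6 ketone of 26 is assumed to follow the Felkin–Anh model (anti to the C7–C8 bond), which gives the 6S carbinol; the lactone is therefore closed with inversion.

## Route

Step 1
Reactants: 1 4-methoxy-3-methylphenylboronic acid; 2 dimethyl (E)-hex-2-enedioate
Product: 3 dimethyl (3S)-3-(4-methoxy-3-methylphenyl)hexanedioate
Conditions: Rh(acac)(C2H4)2 (3 mol %), (R)-BINAP (3.3 mol %), 1 (2.5 equiv), dioxane/H2O 10:1, 100 °C
Reagents that add atoms: none
Why: Hayashi–Miyaura asymmetric 1,4-addition: by the quadrant model for (E)-enoates the aryl–rhodium species carrying (R)-BINAP should add to the α-re face, which puts the aryl group on C7 with the S configuration; the remote saturated ester is a spectator and excess boronic acid offsets protodeboronation.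

Step 2
Reactants: 3 dimethyl (3S)-3-(4-methoxy-3-methylphenyl)hexanedioate
Product: 4 (3S)-3-(4-methoxy-3-methylphenyl)hexanedioic acid
Conditions: LiOH·H2O, THF/H2O, 23 °C; then 1 M HCl
Reagents that add atoms: water (delivered as LiOH/H2O), O
Why: Ester saponification; C7 is β to both carbonyls and cannot epimerise.

Step 3
Reactants: 4 (3S)-3-(4-methoxy-3-methylphenyl)hexanedioic acid
Product: 6 methyl 2-[(1S)-6-methoxy-7-methyl-4-oxo-1,2,3,4-tetrahydronaphthalen-1-yl]acetate, via keto acid 5 (not isolated)
Conditions: CF3SO3H, CH2Cl2, 0 → 23 °C; then MeOH, 40 °C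
Reagents that add atoms: methanol, CO
Why: Intramolecular Friedel–Crafts acylation: the acylium ion of the longer arm closes the six-membered ring (faster than indanone formation by the shorter arm) at the position para to the methyl group, the other ortho position being wedged between the methyl group and the side chain; the untouched acid is then esterified in the same acidic medium (Fischer esterification).

Step 4
Reactants: 6 methyl 2-[(1S)-6-methoxy-7-methyl-4-oxo-1,2,3,4-tetrahydronaphthalen-1-yl]acetate; 7 methylmagnesium bromide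
Product: 9 methyl 2-[(1S)-6-methoxy-4,7-dimethyl-1,2-dihydronaphthalen-1-yl]acetate, via tertiary carbinol 8 (not isolated)
Conditions: 7 (1.3 equiv), CeCl3, THF, −78 °C; aq. NH4Cl; then TsOH·H2O (cat.), PhMe, 60 °C
Reagents that add atoms: methylmagnesium bromide (7), C[Mg]Br
Why: The organocerium reagent made from 7 and CeCl3 adds to the aryl ketone without enolising it and leaves the methyl ester alone; acid-catalysed E1 dehydration of the tertiary benzylic carbinol gives the conjugated C9=C10 olefin, so both C10 epimers of 8 converge.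

Step 5
Reactants: 9 methyl 2-[(1S)-6-methoxy-4,7-dimethyl-1,2-dihydronaphthalen-1-yl]acetate
Product: 10 methyl 2-[(1aR,3S,7bS)-6-methoxy-5,7b-dimethyl-1a,2,3,7b-tetrahydronaphtho[1,2-b]oxiren-3-yl]acetate
Conditions: D-fructose-derived Shi ketone (30 mol %), KHSO5 (as 2KHSO5·KHSO4·K2SO4), K2CO3, Bu4NHSO4, MeCN/CH2(OMe)2/aq. buffer pH 10.5, 0 °C
Reagents that add atoms: potassium peroxymonosulfate, [K+].[O-]S(=O)(=O)OO
Why: Shi epoxidation (chiral dioxirane, spiro transition state): with this ketone the oxygen should reach the C9=C10 face anti to the pseudoaxial C7 arm, so catalyst and substrate preferences reinforce each other and place the C10 oxygen on the face opposite the arm; the basic buffer preserves the acid-labile benzylic epoxide.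

Step 6
Reactants: 10 methyl 2-[(1aR,3S,7bS)-6-methoxy-5,7b-dimethyl-1a,2,3,7b-tetrahydronaphtho[1,2-b]oxiren-3-yl]acetate
Product: 12 methyl 2-[(1R,4R)-4-hydroxy-6-methoxy-4,7-dimethyl-1,4-dihydronaphthalen-1-yl]acetate, via hydroxy selenide 11 (not isolated)
Conditions: PhSeSePh, NaBH4, MeOH/THF, 0 → 40 °C; then 30% H2O2, pyridine, THF, 0 → 23 °C
Reagents that add atoms: none
Why: Phenylselenide opens the epoxide by SN2 at the secondary C9 (C10 is tertiary), and the selenoxide can only syn-eliminate toward C8 because C10 has no hydrogen, which gives the C8=C9 olefin and keeps the C10 carbinol (selenoxide elimination of a β-hydroxy selenide); pyridine buffers the selenium acids so that the tertiary benzylic alcohol does not ionise and aromatise.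

Step 7
Reactants: 12 methyl 2-[(1R,4R)-4-hydroxy-6-methoxy-4,7-dimethyl-1,4-dihydronaphthalen-1-yl]acetate
Product: 13 methyl 2-[(1aR,2S,7S,7aR)-7-hydroxy-5-methoxy-4,7-dimethyl-1a,2,7,7a-tetrahydronaphtho[2,3-b]oxiren-2-yl]acetate
Conditions: mCPBA, NaHCO3, CH2Cl2, 0 °C
Reagents that add atoms: 3-chloroperoxybenzoic acid, O=C(OO)c1cccc(Cl)c1
Why: Hydroxyl-directed peracid epoxidation: the hydrogen bond to the allylic C10 hydroxyl delivers the oxygen syn to it, which is also the face away from the C7 arm, so the C9 oxygen ends up cis to the C10 oxygen; bicarbonate keeps the medium neutral.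

Step 8
Reactants: 13 methyl 2-[(1aR,2S,7S,7aR)-7-hydroxy-5-methoxy-4,7-dimethyl-1a,2,7,7a-tetrahydronaphtho[2,3-b]oxiren-2-yl]acetate
Product: 15 (3aS,4R,5S,9bS)-4,5-dihydroxy-7-methoxy-5,8-dimethyl-3a,4,5,9b-tetrahydronaphtho[2,1-b]furan-2(1H)-one, via epoxy acid 14 (not isolated)
Conditions: LiOH·H2O, THF/H2O, 23 °C; then AcOH to pH 4, 40 °C
Reagents that add atoms: water (delivered as LiOH/H2O), O
Why: Saponification frees the carboxylate, which on mild acidification opens the epoxide by 5-exo attack at C8 from the face of the C7 arm, anti to the oxirane oxygen (epoxy acid lactonisation); this fixes the C8 oxygen cis to C7–C11 and trans to the C9 hydroxyl and ties O8 to C12, so O8 and O9 are differentiated.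

Step 9
Reactants: 15 (3aS,4R,5S,9bS)-4,5-dihydroxy-7-methoxy-5,8-dimethyl-3a,4,5,9b-tetrahydronaphtho[2,1-b]furan-2(1H)-one
Product: 16 (3aS,4R,5S,9bS)-4-[(tert-butyldimethylsilyl)oxy]-5-hydroxy-7-methoxy-5,8-dimethyl-3a,4,5,9b-tetrahydronaphtho[2,1-b]furan-2(1H)-one
Conditions: tBuMe2SiOSO2CF3 (1.1 equiv), 2,6-lutidine, CH2Cl2, −78 °C
Reagents that add atoms: tert-butyldimethylsilyl trifluoromethanesulfonate, CC(C)(C)[Si](C)(C)OS(=O)(=O)C(F)(F)F
Why: Silyl triflate silylation takes place at the secondary C9 hydroxyl; the tertiary benzylic C10 hydroxyl is too hindered for one equivalent at low temperature and must stay free for the furanone closure.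

Step 10
Reactants: 16 (3aS,4R,5S,9bS)-4-[(tert-butyldimethylsilyl)oxy]-5-hydroxy-7-methoxy-5,8-dimethyl-3a,4,5,9b-tetrahydronaphtho[2,1-b]furan-2(1H)-one
Product: 19 2-[(1S,2S,3R,4S)-3-[(tert-butyldimethylsilyl)oxy]-4-hydroxy-6-methoxy-4,7-dimethyl-2-[(triethylsilyl)oxy]-1,2,3,4-tetrahydronaphthalen-1-yl]acetic acid, via lithium carboxylate 17 (not isolated), via bis-triethylsilyl derivative 18 (not isolated)
Conditions: LiOH·H2O (1.1 equiv), THF/H2O, 0 → 23 °C, evaporate; Et3SiCl, imidazole, DMF, 23 °C; then K2CO3 (cat.), MeOH/H2O, 0 °C; pH 5 buffer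
Reagents that add atoms: water (delivered as LiOH/H2O), O; chlorotriethylsilane, CC[Si](Cl)(CC)CC
Why: Hydroxide opens the γ-lactone, the hydroxy carboxylate is persilylated and the labile silyl ester is methanolysed, leaving the O8 triethylsilyl ether and the free acid (standard lactone-to-silyloxy-acid sequence); the acid-labile group on O8 and the robust group on O9 can later be removed one after the other.

Step 11
Reactants: 19 2-[(1S,2S,3R,4S)-3-[(tert-butyldimethylsilyl)oxy]-4-hydroxy-6-methoxy-4,7-dimethyl-2-[(triethylsilyl)oxy]-1,2,3,4-tetrahydronaphthalen-1-yl]acetic acid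
Product: 21 2-[(1S,2S,3R,4S)-3-[(tert-butyldimethylsilyl)oxy]-4-hydroxy-4,7-dimethyl-6-oxo-2-[(triethylsilyl)oxy]-1,2,3,4,5,6,7,8-octahydronaphthalen-1-yl]acetic acid (both epimers at the methyl-bearing ring A carbon, germacrane C4), via dienol ether 20 (not isolated)
Conditions: Li (excess), NH3(l)/THF/tBuOH, −78 → −33 °C; NH4Cl; then (CO2H)2 (0.1 M aq.), THF, 0 °C
Reagents that add atoms: water, O
Why: Birch reduction: with the acid as carboxylate and the benzylic C10 hydroxyl as alkoxide (a poor leaving group, which blocks benzylic C–O hydrogenolysis) the arene is protonated only at its two unsubstituted carbons C2 and C5, leaving the C1=C6 and C3=C4 olefins; cold dilute oxalic acid hydrolyses the enol ether to the C3 ketone without moving the tetrasubstituted C1=C6 olefin into conjugation, and C4 is formed without control.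

Step 12
Reactants: 21 2-[(1S,2S,3R,4S)-3-[(tert-butyldimethylsilyl)oxy]-4-hydroxy-4,7-dimethyl-6-oxo-2-[(triethylsilyl)oxy]-1,2,3,4,5,6,7,8-octahydronaphthalen-1-yl]acetic acid
Product: 24 (7R,8S,9R,10R)-9-[(tert-butyldimethylsilyl)oxy]-1,6-dioxo-8-[(triethylsilyl)oxy]-3,10-epoxy-13-norgermacr-2-en-12-oic acid (both C4 epimers), via hydroxy triketone 22 (not isolated), via hemiketal 23 (not isolated)
Conditions: O3, CH2Cl2/MeOH 4:1, −78 °C; Me2S, −78 → 23 °C; then PPTS (0.2 equiv), 4 Å molecular sieves, PhH, 40 °C
Reagents that add atoms: ozone, [O-][O+]=O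
Why: Ozone adds to the only C=C bond left, the tetrasubstituted ring-fusion olefin C1=C6, and the primary ozonide collapses in methanol to a ketone and a methoxy hydroperoxide that Me2S reduces, so C1 and C6 become ketones and the two six-membered rings merge into the ten-membered carbocycle 22 (closest known type: ozonolysis of a ring-fusion octalin to a cyclodecane-1,6-dione). The ten-membered ring is thus not closed by bond formation but unveiled by scission of the shared bond, which avoids the entropic and transannular cost of a medium-ring cyclisation. In 22 C1 and C3 form a 1,3-diketone and C10 carries a free hydroxyl α′ to C1; under pyridinium tosylate this hydroxyl adds to the C3 carbonyl (5-exo-trig) to give hemiketal 23, and loss of water gives the 3(2H)-furanone, the known acid cyclodehydration of α′-hydroxy 1,3-diketones. No new stereocentre is formed: C7–C10 are untouched and C4 stays a mixture. The oxidation is chemoselective because the enol ether was hydrolysed in step 11 and the arene no longer exists, and the reductive, amine-free work-up avoids base, which would start transannular aldol reactions of the triketone, epimerise C7 (now α to the C6 ketone) or expel the C8 silyloxy group. In the closure the C10 hydroxyl can also add reversibly to C6, but only the C3 adduct can dehydrate to a conjugated vinylogous ester, which is the thermodynamic sink; a Paal–Knorr furan across C3/C6 would be a 2,5-bridged furan with a seven-atom bridge and is disfavoured by strain, and O9 is silylated so that no six-membered pyranone can form.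

Step 13
Reactants: 24 (7R,8S,9R,10R)-9-[(tert-butyldimethylsilyl)oxy]-1,6-dioxo-8-[(triethylsilyl)oxy]-3,10-epoxy-13-norgermacr-2-en-12-oic acid
Product: 26 (4Z,7R,8S,9R,10R)-9-[(tert-butyldimethylsilyl)oxy]-1,6-dioxo-8-[(triethylsilyl)oxy]-3,10-epoxy-13-norgermacra-2,4-dien-12-oic acid, via bis-silyl species 25 (not isolated)
Conditions: Me3SiCl, then LiN(iPr)2 (2.5 equiv), THF, −78 °C; then Pd(OAc)2 (1.1 equiv), MeCN, 23 °C; aq. work-up at pH 5
Reagents that add atoms: none
Why: Saegusa–Ito oxidation: in-situ silylation traps the kinetic C5 enolate of the C6 ketone (C7 is tertiary and more hindered, which also protects its configuration and the β-silyloxy group), and divalent palladium converts the silyl enol ether into the enone by β-hydride elimination from C4, the only β-hydrogen; both C4 epimers converge, and the olefin should be Z because a trans olefin would strain the nine-membered oxygen-bridged ring.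

Step 14
Reactants: 26 (4Z,7R,8S,9R,10R)-9-[(tert-butyldimethylsilyl)oxy]-1,6-dioxo-8-[(triethylsilyl)oxy]-3,10-epoxy-13-norgermacra-2,4-dien-12-oic acid
Product: 27 (4Z,6S,7S,8S,9R,10R)-9-[(tert-butyldimethylsilyl)oxy]-6-hydroxy-1-oxo-8-[(triethylsilyl)oxy]-3,10-epoxy-13-norgermacra-2,4-dien-12-oic acid
Conditions: NaBH4, CeCl3·7H2O, MeOH, −78 °C; NaH2PO4 buffer (pH 5), 0 °C
Reagents that add atoms: none
Why: Luche reduction: the cerium-activated C6 enone carbonyl is reduced 1,2 while the vinylogous-ester carbonyl C1 is left; hydride should attack anti to the C7–C8 bond with the C11 arm beside the carbonyl oxygen (Felkin–Anh; a cerium chelate between carboxylate and ketone would expose the same face), which gives the 6S carbinol, and the cold, weakly acidic work-up keeps the hydroxy acid from lactonising with retention.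

Step 15
Reactants: 27 (4Z,6S,7S,8S,9R,10R)-9-[(tert-butyldimethylsilyl)oxy]-6-hydroxy-1-oxo-8-[(triethylsilyl)oxy]-3,10-epoxy-13-norgermacra-2,4-dien-12-oic acid
Product: 28 (4Z,6R,7S,8S,9R,10R)-9-[(tert-butyldimethylsilyl)oxy]-1-oxo-8-[(triethylsilyl)oxy]-3,10-epoxy-13-norgermacra-2,4-dien-12,6-olide
Conditions: PPh3, DIAD, THF (0.01 M), −20 → 0 °C
Reagents that add atoms: none
Why: Mitsunobu lactonisation: the C6 hydroxyl is activated as an alkoxyphosphonium ion and displaced by the tethered carboxylate in a 5-exo-tet SN2 reaction with inversion, which makes C6 R and the γ-lactone trans-fused (H6 anti to H7).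

Step 16
Reactants: 28 (4Z,6R,7S,8S,9R,10R)-9-[(tert-butyldimethylsilyl)oxy]-1-oxo-8-[(triethylsilyl)oxy]-3,10-epoxy-13-norgermacra-2,4-dien-12,6-olide
Product: 31 (4Z,6R,7S,8S,9R,10R)-9-[(tert-butyldimethylsilyl)oxy]-1-oxo-8-[(triethylsilyl)oxy]-3,10-epoxygermacra-2,4,11(13)-trien-12,6-olide, via Mannich base 29 (not isolated), via ammonium iodide 30 (not isolated)
Conditions: LiN(iPr)2 (1.2 equiv), THF, −78 °C; [Me2N=CH2]I, −78 → 0 °C; then MeI, MeOH, 23 °C; then NaHCO3 (aq.)/CH2Cl2, 23 °C
Reagents that add atoms: dimethylmethyleneammonium iodide, C=[N+](C)C.[I-]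
Why: Kinetic deprotonation of the lactone at C11 (the only C–H directly α to a carbonyl; C15 and C6 are only vinylogously acidic) and Mannich reaction with the iminium salt give 29; N-methylation and mild base-induced β-elimination of trimethylamine give the exo-methylene lactone (Eschenmoser methylenation), and the C11 centre disappears.

Step 17
Reactants: 31 (4Z,6R,7S,8S,9R,10R)-9-[(tert-butyldimethylsilyl)oxy]-1-oxo-8-[(triethylsilyl)oxy]-3,10-epoxygermacra-2,4,11(13)-trien-12,6-olide
Product: 32 (4Z,6R,7R,8S,9R,10R)-9-[(tert-butyldimethylsilyl)oxy]-8-hydroxy-1-oxo-3,10-epoxygermacra-2,4,11(13)-trien-12,6-olide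
Conditions: HF·pyridine, pyridine, THF, 0 °C
Reagents that add atoms: none
Why: Buffered HF·pyridine cleaves the acid-labile triethylsilyl ether on O8 and leaves the hindered, neopentyl-type tert-butyldimethylsilyl ether on O9 (selective desilylation by silyl lability); the acidic medium does not promote translactonisation (the change of the C7 descriptor is only a priority effect).

Step 18
Reactants: 32 (4Z,6R,7R,8S,9R,10R)-9-[(tert-butyldimethylsilyl)oxy]-8-hydroxy-1-oxo-3,10-epoxygermacra-2,4,11(13)-trien-12,6-olide
Product: 33 (4Z,6R,7S,8S,9R,10R)-9-[(tert-butyldimethylsilyl)oxy]-8-(3-methylbutanoyloxy)-1-oxo-3,10-epoxygermacra-2,4,11(13)-trien-12,6-olide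
Conditions: (Me2CHCH2CO)2O, pyridine, DMAP (cat.), CH2Cl2, 0 °C
Reagents that add atoms: 3-methylbutanoic anhydride, CC(C)CC(=O)OC(=O)CC(C)C
Why: DMAP-catalysed acylation esterifies O8 faster than it can attack the lactone carbonyl; pyridine is used in place of a stronger base to suppress translactonisation to O8.

Step 19
Reactants: 33 (4Z,6R,7S,8S,9R,10R)-9-[(tert-butyldimethylsilyl)oxy]-8-(3-methylbutanoyloxy)-1-oxo-3,10-epoxygermacra-2,4,11(13)-trien-12,6-olide
Product: 34 (4Z,6R,7S,8S,9R,10R)-9-hydroxy-8-(3-methylbutanoyloxy)-1-oxo-3,10-epoxygermacra-2,4,11(13)-trien-12,6-olide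
Conditions: HF (48% aq.), MeCN, 0 → 23 °C
Reagents that add atoms: none
Why: Acidic fluoride removes the hindered silyl ether on O9 under conditions in which the C8 ester does not migrate and the furanone, enone and methylene lactone are stable.

Step 20
Reactants: 34 (4Z,6R,7S,8S,9R,10R)-9-hydroxy-8-(3-methylbutanoyloxy)-1-oxo-3,10-epoxygermacra-2,4,11(13)-trien-12,6-olide
Product: 35 (4Z,6R,7S,8S,9R,10R)-9-acetoxy-8-(3-methylbutanoyloxy)-1-oxo-3,10-epoxygermacra-2,4,11(13)-trien-12,6-olide (CNP0255553.1)
Conditions: Ac2O, pyridine, DMAP (cat.), CH2Cl2, 23 °C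
Reagents that add atoms: acetic anhydride, CC(=O)OC(C)=O
Why: DMAP-catalysed acetylation of the hindered C9 hydroxyl completes the target; no stereocentre is touched.

## Compound list

1 | 4-methoxy-3-methylphenylboronic acid | COc1ccc(B(O)O)cc1C | starting material
2 | dimethyl (E)-hex-2-enedioate | COC(=O)/C=C/CCC(=O)OC | starting material
3 | dimethyl (3S)-3-(4-methoxy-3-methylphenyl)hexanedioate | COC(=O)C[C@H](CCC(=O)OC)c1ccc(OC)c(C)c1 | intermediate
4 | (3S)-3-(4-methoxy-3-methylphenyl)hexanedioic acid | OC(=O)C[C@H](CCC(=O)O)c1ccc(OC)c(C)c1 | intermediate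
5 | 2-[(1S)-6-methoxy-7-methyl-4-oxo-1,2,3,4-tetrahydronaphthalen-1-yl]acetic acid | OC(=O)C[C@@H]1CCC(=O)c2cc(OC)c(C)cc21 | intermediate (not isolated)
6 | methyl 2-[(1S)-6-methoxy-7-methyl-4-oxo-1,2,3,4-tetrahydronaphthalen-1-yl]acetate | COC(=O)C[C@@H]1CCC(=O)c2cc(OC)c(C)cc21 | intermediate
7 | methylmagnesium bromide | C[Mg]Br | starting material
8 | methyl 2-[(1S)-4-hydroxy-6-methoxy-4,7-dimethyl-1,2,3,4-tetrahydronaphthalen-1-yl]acetate (both C4 epimers of the tetralin) | COC(=O)C[C@@H]1CCC(C)(O)c2cc(OC)c(C)cc21 | intermediate (not isolated)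
9 | methyl 2-[(1S)-6-methoxy-4,7-dimethyl-1,2-dihydronaphthalen-1-yl]acetate | COC(=O)C[C@@H]1CC=C(C)c2cc(OC)c(C)cc21 | intermediate
10 | methyl 2-[(1aR,3S,7bS)-6-methoxy-5,7b-dimethyl-1a,2,3,7b-tetrahydronaphtho[1,2-b]oxiren-3-yl]acetate | COC(=O)C[C@@H]1C[C@H]3O[C@@]3(C)c2cc(OC)c(C)cc21 | intermediate
11 | methyl 2-[(1R,3S,4S)-4-hydroxy-6-methoxy-4,7-dimethyl-3-(phenylselanyl)-1,2,3,4-tetrahydronaphthalen-1-yl]acetate | COC(=O)C[C@@H]1C[C@H]([Se]c3ccccc3)[C@@](C)(O)c2cc(OC)c(C)cc21 | intermediate (not isolated)
12 | methyl 2-[(1R,4R)-4-hydroxy-6-methoxy-4,7-dimethyl-1,4-dihydronaphthalen-1-yl]acetate | COC(=O)C[C@@H]1C=C[C@@](C)(O)c2cc(OC)c(C)cc21 | intermediate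
13 | methyl 2-[(1aR,2S,7S,7aR)-7-hydroxy-5-methoxy-4,7-dimethyl-1a,2,7,7a-tetrahydronaphtho[2,3-b]oxiren-2-yl]acetate | COC(=O)C[C@@H]1[C@H]3O[C@H]3[C@@](C)(O)c2cc(OC)c(C)cc21 | intermediate
14 | 2-[(1aR,2S,7S,7aR)-7-hydroxy-5-methoxy-4,7-dimethyl-1a,2,7,7a-tetrahydronaphtho[2,3-b]oxiren-2-yl]acetic acid | OC(=O)C[C@@H]1[C@H]3O[C@H]3[C@@](C)(O)c2cc(OC)c(C)cc21 | intermediate (not isolated)
15 | (3aS,4R,5S,9bS)-4,5-dihydroxy-7-methoxy-5,8-dimethyl-3a,4,5,9b-tetrahydronaphtho[2,1-b]furan-2(1H)-one | O=C1C[C@@H]2[C@H](O1)[C@@H](O)[C@@](C)(O)c3cc(OC)c(C)cc32 | intermediate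
16 | (3aS,4R,5S,9bS)-4-[(tert-butyldimethylsilyl)oxy]-5-hydroxy-7-methoxy-5,8-dimethyl-3a,4,5,9b-tetrahydronaphtho[2,1-b]furan-2(1H)-one | O=C1C[C@@H]2[C@H](O1)[C@@H](O[Si](C)(C)C(C)(C)C)[C@@](C)(O)c3cc(OC)c(C)cc32 | intermediate
17 | lithium 2-[(1S,2S,3R,4S)-3-[(tert-butyldimethylsilyl)oxy]-2,4-dihydroxy-6-methoxy-4,7-dimethyl-1,2,3,4-tetrahydronaphthalen-1-yl]acetate | [Li+].[O-]C(=O)C[C@@H]1[C@H](O)[C@@H](O[Si](C)(C)C(C)(C)C)[C@@](C)(O)c2cc(OC)c(C)cc21 | intermediate (not isolated)
18 | triethylsilyl 2-[(1S,2S,3R,4S)-3-[(tert-butyldimethylsilyl)oxy]-4-hydroxy-6-methoxy-4,7-dimethyl-2-[(triethylsilyl)oxy]-1,2,3,4-tetrahydronaphthalen-1-yl]acetate | CC[Si](CC)(CC)OC(=O)C[C@@H]1[C@H](O[Si](CC)(CC)CC)[C@@H](O[Si](C)(C)C(C)(C)C)[C@@](C)(O)c2cc(OC)c(C)cc21 | intermediate (not isolated)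
19 | 2-[(1S,2S,3R,4S)-3-[(tert-butyldimethylsilyl)oxy]-4-hydroxy-6-methoxy-4,7-dimethyl-2-[(triethylsilyl)oxy]-1,2,3,4-tetrahydronaphthalen-1-yl]acetic acid | OC(=O)C[C@@H]1[C@H](O[Si](CC)(CC)CC)[C@@H](O[Si](C)(C)C(C)(C)C)[C@@](C)(O)c2cc(OC)c(C)cc21 | intermediate
20 | 2-[(1S,2S,3R,4S)-3-[(tert-butyldimethylsilyl)oxy]-4-hydroxy-6-methoxy-4,7-dimethyl-2-[(triethylsilyl)oxy]-1,2,3,4,5,8-hexahydronaphthalen-1-yl]acetic acid | OC(=O)C[C@@H]1[C@H](O[Si](CC)(CC)CC)[C@@H](O[Si](C)(C)C(C)(C)C)[C@@](C)(O)C2=C1CC(C)=C(OC)C2 | intermediate (not isolated)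
21 | 2-[(1S,2S,3R,4S)-3-[(tert-butyldimethylsilyl)oxy]-4-hydroxy-4,7-dimethyl-6-oxo-2-[(triethylsilyl)oxy]-1,2,3,4,5,6,7,8-octahydronaphthalen-1-yl]acetic acid (both epimers at germacrane C4) | OC(=O)C[C@@H]1[C@H](O[Si](CC)(CC)CC)[C@@H](O[Si](C)(C)C(C)(C)C)[C@@](C)(O)C2=C1CC(C)C(=O)C2 | intermediate
22 | (7R,8S,9R,10R)-9-[(tert-butyldimethylsilyl)oxy]-10-hydroxy-1,3,6-trioxo-8-[(triethylsilyl)oxy]-13-norgermacran-12-oic acid (both C4 epimers) | OC(=O)C[C@@H]1[C@H](O[Si](CC)(CC)CC)[C@@H](O[Si](C)(C)C(C)(C)C)[C@@](C)(O)C(=O)CC(=O)C(C)CC1=O | intermediate (not isolated)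
23 | (7R,8S,9R,10R)-9-[(tert-butyldimethylsilyl)oxy]-3-hydroxy-1,6-dioxo-8-[(triethylsilyl)oxy]-3,10-epoxy-13-norgermacran-12-oic acid (C3 hemiketal, both C4 epimers) | OC(=O)C[C@@H]1[C@H](O[Si](CC)(CC)CC)[C@@H](O[Si](C)(C)C(C)(C)C)[C@@]2(C)OC(O)(CC2=O)C(C)CC1=O | intermediate (not isolated)
24 | (7R,8S,9R,10R)-9-[(tert-butyldimethylsilyl)oxy]-1,6-dioxo-8-[(triethylsilyl)oxy]-3,10-epoxy-13-norgermacr-2-en-12-oic acid (both C4 epimers) | OC(=O)C[C@@H]1[C@H](O[Si](CC)(CC)CC)[C@@H](O[Si](C)(C)C(C)(C)C)[C@@]2(C)OC(=CC2=O)C(C)CC1=O | intermediate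
25 | trimethylsilyl (7R,8S,9R,10R)-9-[(tert-butyldimethylsilyl)oxy]-1-oxo-8-[(triethylsilyl)oxy]-6-[(trimethylsilyl)oxy]-3,10-epoxy-13-norgermacra-2,5-dien-12-oate (both C4 epimers) | C[Si](C)(C)OC(=O)C[C@@H]1[C@H](O[Si](CC)(CC)CC)[C@@H](O[Si](C)(C)C(C)(C)C)[C@@]2(C)OC(=CC2=O)C(C)C=C1O[Si](C)(C)C | intermediate (not isolated)
26 | (4Z,7R,8S,9R,10R)-9-[(tert-butyldimethylsilyl)oxy]-1,6-dioxo-8-[(triethylsilyl)oxy]-3,10-epoxy-13-norgermacra-2,4-dien-12-oic acid | OC(=O)C[C@@H]1[C@H](O[Si](CC)(CC)CC)[C@@H](O[Si](C)(C)C(C)(C)C)[C@@]2(C)OC(=CC2=O)/C(C)=C\C1=O | intermediate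
27 | (4Z,6S,7S,8S,9R,10R)-9-[(tert-butyldimethylsilyl)oxy]-6-hydroxy-1-oxo-8-[(triethylsilyl)oxy]-3,10-epoxy-13-norgermacra-2,4-dien-12-oic acid | OC(=O)C[C@@H]1[C@H](O[Si](CC)(CC)CC)[C@@H](O[Si](C)(C)C(C)(C)C)[C@@]2(C)OC(=CC2=O)/C(C)=C\[C@@H]1O | intermediate
28 | (4Z,6R,7S,8S,9R,10R)-9-[(tert-butyldimethylsilyl)oxy]-1-oxo-8-[(triethylsilyl)oxy]-3,10-epoxy-13-norgermacra-2,4-dien-12,6-olide | C1C(=O)O[C@@H]2/C=C(/C)C3=CC(=O)[C@](C)(O3)[C@H](O[Si](C)(C)C(C)(C)C)[C@@H](O[Si](CC)(CC)CC)[C@@H]12 | intermediate
29 | (4Z,6R,7S,8S,9R,10R)-9-[(tert-butyldimethylsilyl)oxy]-13-(dimethylamino)-1-oxo-8-[(triethylsilyl)oxy]-3,10-epoxygermacra-2,4-dien-12,6-olide (both C11 epimers) | CN(C)CC1C(=O)O[C@@H]2/C=C(/C)C3=CC(=O)[C@](C)(O3)[C@H](O[Si](C)(C)C(C)(C)C)[C@@H](O[Si](CC)(CC)CC)[C@@H]12 | intermediate (not isolated)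
30 | N,N,N-trimethylammonium iodide of 29 (quaternised at the C13 nitrogen, both C11 epimers) | C[N+](C)(C)CC1C(=O)O[C@@H]2/C=C(/C)C3=CC(=O)[C@](C)(O3)[C@H](O[Si](C)(C)C(C)(C)C)[C@@H](O[Si](CC)(CC)CC)[C@@H]12.[I-] | intermediate (not isolated)
31 | (4Z,6R,7S,8S,9R,10R)-9-[(tert-butyldimethylsilyl)oxy]-1-oxo-8-[(triethylsilyl)oxy]-3,10-epoxygermacra-2,4,11(13)-trien-12,6-olide | C=C1C(=O)O[C@@H]2/C=C(/C)C3=CC(=O)[C@](C)(O3)[C@H](O[Si](C)(C)C(C)(C)C)[C@@H](O[Si](CC)(CC)CC)[C@@H]12 | intermediate
32 | (4Z,6R,7R,8S,9R,10R)-9-[(tert-butyldimethylsilyl)oxy]-8-hydroxy-1-oxo-3,10-epoxygermacra-2,4,11(13)-trien-12,6-olide | C=C1C(=O)O[C@@H]2/C=C(/C)C3=CC(=O)[C@](C)(O3)[C@H](O[Si](C)(C)C(C)(C)C)[C@@H](O)[C@@H]12 | intermediate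
33 | (4Z,6R,7S,8S,9R,10R)-9-[(tert-butyldimethylsilyl)oxy]-8-(3-methylbutanoyloxy)-1-oxo-3,10-epoxygermacra-2,4,11(13)-trien-12,6-olide | C=C1C(=O)O[C@@H]2/C=C(/C)C3=CC(=O)[C@](C)(O3)[C@H](O[Si](C)(C)C(C)(C)C)[C@@H](OC(=O)CC(C)C)[C@@H]12 | intermediate
34 | (4Z,6R,7S,8S,9R,10R)-9-hydroxy-8-(3-methylbutanoyloxy)-1-oxo-3,10-epoxygermacra-2,4,11(13)-trien-12,6-olide | C=C1C(=O)O[C@@H]2/C=C(/C)C3=CC(=O)[C@](C)(O3)[C@H](O)[C@@H](OC(=O)CC(C)C)[C@@H]12 | intermediate
35 | (4Z,6R,7S,8S,9R,10R)-9-acetoxy-8-(3-methylbutanoyloxy)-1-oxo-3,10-epoxygermacra-2,4,11(13)-trien-12,6-olide (CNP0255553.1) | C=C1C(=O)O[C@@H]2/C=C(/C)C3=CC(=O)[C@](C)(O3)[C@H](OC(C)=O)[C@@H](OC(=O)CC(C)C)[C@@H]12 | target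

## Step count and least certain steps

Total step count: 20. Longest linear sequence: 20 steps (1 and 2 to 35).

Step 12 (key step). The most likely failure is a transannular aldol condensation of the triketone before the furanone closes, or fragmentation next to the C10 hydroxyl during ozonolysis. The cause is that C2 of the 1,3-diketone is a strong carbon nucleophile five atoms from the C6 ketone, and the intermediate carbonyl oxide sits beside a free tertiary carbinol. The fallback sets out from 21 and returns at 24. The C3 ketone of 21 is converted under aprotic conditions (1,2-bis(trimethylsilyloxy)ethane, catalytic Me3SiOSO2CF3, −78 °C) into the C3 ethylene ketal of the octalin F1. Ozonolysis of F1 with Me2S work-up then gives the ring-opened C1,C6-diketone C3 ketal F2, which contains no 1,3- or 1,4-dicarbonyl pair and no doubly activated C2. Mild aqueous acid finally ionises the ketal at C3 in the presence of the C10 hydroxyl, which captures the oxocarbenium ion and, after loss of the diol, gives 24 without the free triketone ever being present.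

Step 14. The risk is reversed or poor facial selectivity of hydride delivery, because the medium ring may not adopt the conformation on which the Felkin–Anh argument rests. The fallback sets out from 26 and returns at 28. If the same reduction delivers the 6R hydroxy acid F3, it is closed with retention by activating the carboxyl group (carbodiimide with DMAP, or a mixed anhydride) and not the hydroxyl. A mixture of both carbinols can be separated and each epimer sent through its own closure, so both converge on 28.

Step 16. The risk is proton transfer from the vinylogous positions (C15, C6) to the lactone enolate, or degradation of the dienone under the amide base, since these positions are thermodynamically more acidic than C11. The fallback sets out from 28 and returns at 31. Chelation-driven carboxylation with MeOMgOCO2Me in DMF can occur only at a carbon that forms a magnesium β-dicarbonyl chelate, that is at C11, and gives the α-carboxy lactone F4. Treatment of F4 with aqueous formaldehyde and diethylamine in buffered acetic acid then effects Mannich reaction, decarboxylation and elimination to 31.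

Step 13. The risk is inefficient palladium-mediated oxidation of the hindered medium-ring silyl enol ether (protodesilylation back to the ketone, or β-hydride elimination into the E olefin), together with any equilibration of the enolate toward C7. The fallback sets out from 24 and returns at 26. The kinetic lithium enolate is quenched with PhSeBr at −78 °C to give the C5 phenylselanyl ketone F5, and oxidation with H2O2 and pyridine triggers selenoxide syn-elimination, which can only run toward C4 and gives 26 under neutral conditions.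

Step 5. The risk is insufficient facial selectivity in the epoxidation: the C7 arm is only homoallylic to C9, and the catalyst preference for an olefin with the aryl group cis to the ring chain is less secure than for simple trans olefins. The fallback sets out from 9 and returns at 12, replacing steps 5 and 6. In a Schenck ene reaction (O2, tetraphenylporphyrin, visible light, CH2Cl2, −20 °C) singlet oxygen must abstract the pseudoaxial C8 hydrogen, which lies anti to the pseudoaxial C7 arm, and delivers oxygen suprafacially to C10 on that face, giving the tertiary allylic hydroperoxide F6. Reduction of F6 with PPh3 gives 12.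

## Further compounds

F1 | step 12 | 2-[(1S,2S,3R,4S)-3-[(tert-butyldimethylsilyl)oxy]-6,6-(ethane-1,2-diyldioxy)-4-hydroxy-4,7-dimethyl-2-[(triethylsilyl)oxy]-1,2,3,4,5,6,7,8-octahydronaphthalen-1-yl]acetic acid (C3 dioxolane of 21, both C4 epimers) | OC(=O)C[C@@H]1[C@H](O[Si](CC)(CC)CC)[C@@H](O[Si](C)(C)C(C)(C)C)[C@@](C)(O)C2=C1CC(C)C3(OCCO3)C2
F2 | step 12 | (7R,8S,9R,10R)-9-[(tert-butyldimethylsilyl)oxy]-3,3-(ethane-1,2-diyldioxy)-10-hydroxy-1,6-dioxo-8-[(triethylsilyl)oxy]-13-norgermacran-12-oic acid (both C4 epimers) | OC(=O)C[C@@H]1[C@H](O[Si](CC)(CC)CC)[C@@H](O[Si](C)(C)C(C)(C)C)[C@@](C)(O)C(=O)CC3(OCCO3)C(C)CC1=O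
F3 | step 14 | (4Z,6R,7S,8S,9R,10R)-9-[(tert-butyldimethylsilyl)oxy]-6-hydroxy-1-oxo-8-[(triethylsilyl)oxy]-3,10-epoxy-13-norgermacra-2,4-dien-12-oic acid | OC(=O)C[C@@H]1[C@H](O[Si](CC)(CC)CC)[C@@H](O[Si](C)(C)C(C)(C)C)[C@@]2(C)OC(=CC2=O)/C(C)=C\[C@H]1O
F4 | step 16 | (4Z,6R,7S,8S,9R,10R)-9-[(tert-butyldimethylsilyl)oxy]-1-oxo-8-[(triethylsilyl)oxy]-3,10-epoxygermacra-2,4-dien-12,6-olid-13-oic acid (both C11 epimers) | OC(=O)C1C(=O)O[C@@H]2/C=C(/C)C3=CC(=O)[C@](C)(O3)[C@H](O[Si](C)(C)C(C)(C)C)[C@@H](O[Si](CC)(CC)CC)[C@@H]12
F5 | step 13 | (7R,8S,9R,10R)-9-[(tert-butyldimethylsilyl)oxy]-1,6-dioxo-5-(phenylselanyl)-8-[(triethylsilyl)oxy]-3,10-epoxy-13-norgermacr-2-en-12-oic acid (C4 and C5 epimers) | OC(=O)C[C@@H]1[C@H](O[Si](CC)(CC)CC)[C@@H](O[Si](C)(C)C(C)(C)C)[C@@]2(C)OC(=CC2=O)C(C)C([Se]c3ccccc3)C1=O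
F6 | step 5 | methyl 2-[(1R,4R)-4-hydroperoxy-6-methoxy-4,7-dimethyl-1,4-dihydronaphthalen-1-yl]acetate | COC(=O)C[C@@H]1C=C[C@@](C)(OO)c2cc(OC)c(C)cc21
A1 | alternative 1 | ten-membered 1-ethoxy-2-en-3-one with trans C8=C9, C6 and C10 methoxymethyl ethers and a 12-(methoxymethoxy)-11(13)-ene side chain | COCO[C@@H]1/C=C(/C)C(=O)/C=C(OCC)\[C@](C)(OCOC)/C=C/[C@H]1C(COCOC)=C
A2 | alternative 2 | furanone–methylene lactone diene with vinyl groups on C7 and C10 | C=C1C(=O)O[C@H](/C=C(/C)C2=CC(=O)[C@](C)(O2)C=C)[C@H]1C=C
A3 | alternative 2 | bicyclic furanone-bridged methylene lactone with cis C8=C9 | C=C1C(=O)O[C@@H]2/C=C(/C)C3=CC(=O)[C@](C)(O3)/C=C\[C@@H]12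
A4 | alternative 3 | C6 diazo(diethoxyphosphoryl)acetate of the ten-membered furanone core with the C8/C9 acetonide | CCOP(=O)(OCC)C(=[N+]=[N-])C(=O)O[C@@H]1/C=C(/C)C2=CC(=O)[C@](C)(O2)[C@@H]3OC(C)(C)O[C@H]3C1
A5 | alternative 3 | α-(diethoxyphosphoryl) γ-lactone of the furanone core with the C8/C9 acetonide | CCOP(=O)(OCC)[C@@H]1C(=O)O[C@@H]2/C=C(/C)C3=CC(=O)[C@](C)(O3)[C@@H]4OC(C)(C)O[C@H]4[C@@H]12
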